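You want to know how much target stands in the winter flask at 25 min, and which option, if any, adds to it.

| flask | solid substrate | temperature | remark | time |
|---|---|---|---|---|
| winter | 0.80 M | 5 °C | the very flask that is asked about, followed so far |  |
| dusk | 0.54 M | 0 °C | run made earlier |  |
| flask | 0.80 M | 5 °C |  | 25 min |

| winter: time / min | winter: target / % | dusk: time / min | dusk: target / % |
|---|---|---|---|
| 1.33 | 2 | 0.667 | 0 |
| 4.00 | 15 | 2.00 | 5 |
| 8.00 | 22 | 3.00 | 5 |
| 10.0 | 24 | 5.00 | 11 |
| 15.0 | 22 | 8.00 | 20 |
| 20.0 | 20 | 10.0 | 22 |
| 25.0 | 18 | 12.0 | 24 |

(scatter of a reading: 1.5 percentage points)

1. target, in percent of the solid substrate first charged, at 25 min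
2. the option that brings most further target ("none" if no option brings more than 2 percentage points) (maple / birch / elm / none)
3. target present, with what was taken out counted in, in percent of the solid substrate first charged, after maple
4. target present, with what was taken out counted in, in percent of the solid substrate first charged, after elm

- solid, in amounts per volume of the solution: solid substrate
- removed target is counted in
- steps under discussion: intermediate C -> target; solid substrate <-> starting material; starting material -> intermediate A; intermediate A -> intermediate C; starting material <-> intermediate B; starting material -> intermediate C; target <-> isomer of the product; intermediate C -> side product; intermediate C <-> intermediate D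
- at the start none of the solid substrate is in solution

- maple: at 25 min take out 90 % of the target then present, then wait 25 min
- birch: change nothing and wait 25 min more
- elm: at 25 min raise the temperature by 25 K, then wait 25 min

Start from the balance on the solid substrate, the limiting reagent: whatever is not target is somewhere else in the flask. At the last winter reading 82.0 % of the charge is not target; call this the unseen share. Whatever an option adds to target must come out of it.

Now read the winter run as a ladder of rates, fastest first. Target first gains 13 percentage points in 2.67 min, which is faster than the next 7 points in 4.00 min. From the top reading it falls 6 points in 15.0 min, slower than either rise.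

At that top reading the unseen share is already 76.0 %, so nearly all of it stood before the fall began. The winter fall of 6 points is less than the 76.0 % unseen before it, so that tail does not measure what can return.

My own reckoning puts target in the winter flask now near 18 %, give or take 1.5 points, and leaves the best option open: target readings do not split the unseen share into what can return and what cannot.

The forecast gives 18 % now, maple as best, 22 % after maple and 16 % after elm, reckoning that “roughly 12% isomer has accumulated by 25 min”. There my reckoning differs, since it names no split.

The winter flask gives 19.8 % at 25 min, and elm is best, with 42.6 % after elm against 31.6 % after maple.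

    intermediate C → target (k = 0.0140 s⁻¹, Ea = 70.0 kJ mol⁻¹)
    solid substrate ⇌ starting material, rate k2*(cs2 - [starting material]) while solid is left; crystals form when [starting material] > cs2 (solubility = 0.290 M, k = 0.0210 s⁻¹)
    starting material → intermediate A (k = 0.0980 s⁻¹, Ea = 69.0 kJ mol⁻¹)
    intermediate A → intermediate C (k = 0.00430 s⁻¹, Ea = 78.0 kJ mol⁻¹)
    starting material ⇌ intermediate B (K = 2.70, k = 0.0220 s⁻¹, Ea = 67.0 kJ mol⁻¹, ΔH = −25.0 kJ mol⁻¹)
    starting material → intermediate C (k = 0.00470 s⁻¹, Ea = 89.0 kJ mol⁻¹)
    target ⇌ isomer of the product (K = 2.10, k = 0.00390 s⁻¹, Ea = 70.0 kJ mol⁻¹, ΔH = −45.0 kJ mol⁻¹)
    intermediate C → side product (k = 0.00910 s⁻¹, Ea = 70.0 kJ mol⁻¹)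
    intermediate C ⇌ intermediate D (K = 0.860, k = 0.00190 s⁻¹, Ea = 80.0 kJ mol⁻¹, ΔH = −34.0 kJ mol⁻¹)
    (constants at 5 °C)

The unseen share of the winter flask is 80.2 %, holding 40.0 % isomer of the product and 38.9 % side product at 25.0 min. The neighbouring flask, the same charge at 30 °C, holds 42.6 % target at 25.0 min, so its unseen share is 57.4 %, with side product at 39.4 % and isomer of the product at 18.0 %.

(The readings stem from a simulated flask for substances that don't exist.)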